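**Retrosynthetic overview**

1. The target is a 2-methyl-3-alkyl-1,4-naphthoquinone. The C4 carbonyl is added last by para-oxidation of the 1-naphthol 39, in which C4 still carries H.
2. Ring B of 39 is made in one operation from the acyclic diazo enone 35: a photochemical Wolff shift forms C2–C3 and a ketene electrocyclisation forms C1–C8a. Ring A is bought as benzaldehyde, so ring B is the only ring formed.
3. Enabling feature: ring B is a C1(=O)–C2(Me)=C3(chain)–C4 unit fused to an unsubstituted benzo ring. It maps onto a ketene O=C1=C2(Me)–C3(R)=C4H–Ph whose two ortho carbons are equivalent, and the cyclobutenone/ketene equilibrium makes the styryl geometry irrelevant.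
4. 35 comes from the C43 alkyne 27 by carboalumination and Pd-catalysed allylation with the Morita–Baylis–Hillman bromide 31 (from benzaldehyde and ethyl vinyl ketone), then diazo transfer.
5. 27 comes from hexaprenyl sulfone 12 (two farnesyl units) and the chiral iodide 23, whose two stereocentres are taken from (S)-citronellyl bromide and (R)-3-bromo-2-methylpropan-1-ol.

Key step: step 21

Remark: "C45 chain" means (2E,7R,11S,14E,18E,22E,26E,30E)-3,7,11,15,19,23,27,31,35-nonamethylhexatriaconta-2,14,18,22,26,30,34-heptaen-1-yl and "hexaprenyl" means (2E,6E,10E,14E,18E)-3,7,11,15,19,23-hexamethyltetracosa-2,6,10,14,18,22-hexaen-1-yl. The two saturated stereocentres have the spatial sense of natural phytol (C11 reads S only because the unsaturated neighbour outranks the saturated one). No bond to either stereocentre is made or broken in the route. Compounds 1, 5, 13, 15, 28 and 29 are assumed to be commercial, the chiral and olefinic ones in high isomeric purity.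

**Route**

Step 1
Reactants: 1 (2E,6E)-farnesol
Product: 2 (2E,6E)-farnesyl acetate
Conditions: Ac2O, pyridine, DMAP (cat.), CH2Cl2, 0 °C → rt
Reagents that add atoms: acetic anhydride, CC(=O)OC(C)=O
Why: Routine O-acylation masks the allylic alcohol so that the allylic oxidation and the sulfone alkylation act only at the far end of the chain.

Step 2
Reactants: 2 (2E,6E)-farnesyl acetate
Product: 3 (2E,6E,10E)-12-hydroxyfarnesyl acetate
Conditions: SeO2 (cat.), t-BuOOH, salicylic acid (cat.), CH2Cl2, rt
Reagents that add atoms: tert-butyl hydroperoxide, CC(C)(C)OO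
Why: SeO2-catalysed allylic oxidation (ene reaction then [2,3]-sigmatropic shift) is known to hydroxylate the terminal trans-methyl group of prenyl chains with E-selectivity.

Step 3
Reactants: 3 (2E,6E,10E)-12-hydroxyfarnesyl acetate
Product: 4 (2E,6E,10E)-12-bromofarnesyl acetate
Conditions: CBr4, PPh3, CH2Cl2, −20 → 0 °C
Reagents that add atoms: carbon tetrabromide, BrC(Br)(Br)Br
Why: Appel bromination of a primary allylic alcohol proceeds by SN2 at low temperature and should leave the E-alkene and the acetate untouched.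

Step 4
Reactants: 5 (2E,6E)-farnesyl bromide
Product: 6 (2E,6E)-farnesyl phenyl sulfone
Conditions: PhSO2Na, DMF, rt
Reagents that add atoms: sodium benzenesulfinate, [Na+].[O-]S(=O)c1ccccc1
Why: S-alkylation of the sulfinate by SN2 at the primary allylic bromide gives the allylic sulfone needed as a stabilised C1 nucleophile.

Step 5
Reactants: 6 (2E,6E)-farnesyl phenyl sulfone; 4 (2E,6E,10E)-12-bromofarnesyl acetate
Product: 8 (phenylsulfonyl)hexaprenyl acetate (sulfone on C13; racemic at C13), via lithio sulfone 7 (not isolated)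
Conditions: n-BuLi, THF/DMPU, −78 °C; then 4, −78 °C
Reagents that add atoms: n-butyllithium, [Li]CCCC (lithium of 7 only)
Why: Julia-type alkylation of the α-sulfonyl allyl anion occurs at its α-carbon by SN2 on the allylic bromide, joining the two C15 units head to tail without touching any alkene geometry.

Step 6
Reactants: 8 (phenylsulfonyl)hexaprenyl acetate
Product: 10 all-E-hexaprenol, via sulfone alcohol 9 (not isolated)
Conditions: LiBHEt3 (excess), THF, 0 °C; then PdCl2(dppp) (cat.), 0 °C → rt
Reagents that add atoms: none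
Why: Hydride first cleaves the acetate to an alkoxide that palladium does not ionise, then palladium-catalysed reductive desulfonylation delivers hydride through the π-allyl complex to the less substituted terminus, which should keep the trisubstituted E-alkene in place.

Step 7
Reactants: 10 all-E-hexaprenol
Product: 12 hexaprenyl phenyl sulfone, via hexaprenyl bromide 11 (not isolated)
Conditions: PBr3, pyridine (cat.), Et2O, −10 °C; aqueous wash, solvent exchanged without purification; then PhSO2Na, DMF, rt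
Reagents that add atoms: phosphorus tribromide, BrP(Br)Br (bromine of 11 only); sodium benzenesulfinate, [Na+].[O-]S(=O)c1ccccc1
Why: Bromination of the primary allylic alcohol followed by sulfinate SN2 is the standard telescoped route to polyprenyl sulfones and avoids storing the labile bromide.

Step 8
Reactants: 13 (2R)-3-bromo-2-methylpropan-1-ol
Product: 14 [(2R)-3-bromo-2-methylpropoxy](tert-butyl)dimethylsilane
Conditions: TBSCl, imidazole, DMF, rt
Reagents that add atoms: tert-butyldimethylsilyl chloride, CC(C)(C)[Si](C)(C)Cl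
Why: Silylation protects the hydroxyl so that the bromide end can be turned into a Grignard reagent.

Step 9
Reactants: 14 [(2R)-3-bromo-2-methylpropoxy](tert-butyl)dimethylsilane; 15 (6S)-8-bromo-2,6-dimethyloct-2-ene ((S)-citronellyl bromide)
Product: 17 tert-butyldimethyl{[(2S,6R)-2,6,10-trimethylundec-9-en-1-yl]oxy}silane, via Grignard reagent 16 (not isolated)
Conditions: Mg, THF, 40 °C; then 15, Li2CuCl4 (cat.), THF, −10 °C → rt
Reagents that add atoms: magnesium, [Mg] (in 16 only)
Why: Copper-catalysed sp3–sp3 coupling of a primary Grignard reagent with a primary alkyl bromide (Kochi-type) joins the two chiral-pool pieces, and both stereocentres are carried over unchanged (the descriptor at C2 changes only through CIP priorities).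

Step 10
Reactants: 17 tert-butyldimethyl{[(2S,6R)-2,6,10-trimethylundec-9-en-1-yl]oxy}silane
Product: 19 (4R,8S)-9-[(tert-butyldimethylsilyl)oxy]-4,8-dimethylnonan-1-ol, via aldehyde 18 (not isolated)
Conditions: O3, CH2Cl2/MeOH, −78 °C; then NaBH4, −78 °C → rt
Reagents that add atoms: ozone, [O-][O+]=O
Why: Ozonolysis with reductive work-up cleaves the only C=C bond to a primary alcohol, the isopropylidene carbons leaving as acetone that is reduced in the flask.

Step 11
Reactants: 19 (4R,8S)-9-[(tert-butyldimethylsilyl)oxy]-4,8-dimethylnonan-1-ol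
Product: 20 tert-butyl{[(2S,6R)-9-iodo-2,6-dimethylnonyl]oxy}dimethylsilane
Conditions: I2, PPh3, imidazole, CH2Cl2, 0 °C → rt
Reagents that add atoms: iodine, II
Why: Appel-type iodination converts the unhindered primary alcohol into the iodide by SN2 under neutral conditions that the silyl ether tolerates.

Step 12
Reactants: 20 tert-butyl{[(2S,6R)-9-iodo-2,6-dimethylnonyl]oxy}dimethylsilane
Product: 21 tert-butyl{[(2S,6R)-2,6-dimethyl-11-(trimethylsilyl)undec-10-yn-1-yl]oxy}dimethylsilane
Conditions: HC≡CSiMe3, n-BuLi, THF, −78 °C; then 20, DMPU, −78 °C → rt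
Reagents that add atoms: ethynyltrimethylsilane, C#C[Si](C)(C)C
Why: SN2 alkylation of the lithium acetylide by the primary iodide installs the two carbons of the future first prenyl unit, with the silyl cap protecting the alkyne C–H through the later carbanion and hydride steps.

Step 13
Reactants: 21 tert-butyl{[(2S,6R)-2,6-dimethyl-11-(trimethylsilyl)undec-10-yn-1-yl]oxy}dimethylsilane
Product: 22 (2S,6R)-2,6-dimethyl-11-(trimethylsilyl)undec-10-yn-1-ol
Conditions: camphorsulfonic acid (cat.), MeOH/CH2Cl2, 0 °C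
Reagents that add atoms: none
Why: Acid-catalysed methanolysis removes the primary silyl ether, while the alkynyl C–Si bond, which is labile only to base or fluoride, should survive.

Step 14
Reactants: 22 (2S,6R)-2,6-dimethyl-11-(trimethylsilyl)undec-10-yn-1-ol
Product: 23 [(6R,10S)-11-iodo-6,10-dimethylundec-1-yn-1-yl]trimethylsilane
Conditions: I2, PPh3, imidazole, CH2Cl2, 0 °C → rt
Reagents that add atoms: iodine, II
Why: Appel-type iodination gives the primary iodide needed for the sulfone alkylation without touching the adjacent stereocentre.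

Step 15
Reactants: 12 hexaprenyl phenyl sulfone; 23 [(6R,10S)-11-iodo-6,10-dimethylundec-1-yn-1-yl]trimethylsilane
Product: 25 [(6R,10S,13E,17E,21E,25E,29E)-6,10,14,18,22,26,30,34-octamethyl-12-(phenylsulfonyl)pentatriaconta-13,17,21,25,29,33-hexaen-1-yn-1-yl]trimethylsilane (both epimers at C12), via lithio sulfone 24 (not isolated)
Conditions: n-BuLi, THF/DMPU, −78 °C; then 23, −78 → 0 °C
Reagents that add atoms: n-butyllithium, [Li]CCCC (lithium of 24 only)
Why: Julia-type α-alkylation of the allylic sulfone anion with the primary iodide (DMPU to speed the SN2 at the β-branched carbon) joins the hexaene to the chiral segment with no risk to alkene geometry, and the new sulfone-bearing centre is removed in the next step.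

Step 16
Reactants: 25 the C12 sulfone of step 15
Product: 27 (6R,10S,13E,17E,21E,25E,29E)-6,10,14,18,22,26,30,34-octamethylpentatriaconta-13,17,21,25,29,33-hexaen-1-yne, via silylalkyne 26 (not isolated)
Conditions: PdCl2(dppp) (cat.), LiBHEt3, THF, 0 °C; then K2CO3, MeOH, rt
Reagents that add atoms: none
Why: Palladium-catalysed reductive desulfonylation (hydride to the less substituted π-allyl terminus, alkene position and geometry kept) is followed in the same flask by base-mediated methanolysis of the alkynylsilane to free the terminal alkyne.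

Step 17
Reactants: 28 benzaldehyde; 29 pent-1-en-3-one (ethyl vinyl ketone)
Product: 30 2-[hydroxy(phenyl)methyl]pent-1-en-3-one (racemic)
Conditions: DABCO (cat.), THF, rt
Reagents that add atoms: none
Why: The Morita–Baylis–Hillman reaction joins the aldehyde carbon to the α-carbon of the vinyl ketone, assembling in one step the future C4, C3, C1, C2 and methyl of ring B together with the benzo ring.

Step 18
Reactants: 30 2-[hydroxy(phenyl)methyl]pent-1-en-3-one
Product: 31 (1Z)-2-(bromomethyl)-1-phenylpent-1-en-3-one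
Conditions: PBr3, Et2O, 0 °C → rt
Reagents that add atoms: phosphorus tribromide, BrP(Br)Br
Why: Bromination of a Morita–Baylis–Hillman alcohol proceeds with allylic transposition (SN2') to the thermodynamically preferred conjugated primary bromide.

Step 19
Reactants: 27 the C43 terminal alkyne of step 16; 31 (1Z)-2-(bromomethyl)-1-phenylpent-1-en-3-one
Product: 33 (1E)-2-(C45 chain)-1-phenylpent-1-en-3-one, via alkenylalane 32 (not isolated)
Conditions: Me3Al, Cp2ZrCl2 (cat.), CH2Cl2, 0 °C → rt; excess Me3Al removed in vacuo; then 31, Pd(PPh3)4 (cat.), THF, 0 °C → rt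
Reagents that add atoms: trimethylaluminium, C[Al](C)C
Why: Negishi zirconium-catalysed syn-carboalumination fixes the 2E geometry of the first prenyl unit (methyl to the internal carbon), and the palladium-catalysed alkenylalane–allylic bromide cross-coupling then forms the CH2–alkenyl bond at the less hindered allyl terminus with retention at the alkenyl carbon.

Step 20
Reactants: 33 (1E)-2-(C45 chain)-1-phenylpent-1-en-3-one
Product: 35 (1E)-4-diazo-2-(C45 chain)-1-phenylpent-1-en-3-one, via trifluoroacetyl ketone 34 (not isolated)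
Conditions: LiN(SiMe3)2, THF, −78 °C; CF3CO2CH2CF3, −78 °C; cold aqueous work-up, crude used at once; then MsN3, Et3N, H2O, MeCN, rt
Reagents that add atoms: methanesulfonyl azide, CS(=O)(=O)N=[N+]=[N-]; 2,2,2-trifluoroethyl trifluoroacetate, O=C(OCC(F)(F)F)C(F)(F)F (in 34 only)
Why: Detrifluoroacetylative (Regitz-type) diazo transfer works because the ethyl CH2 is trifluoroacetylated through the kinetic α'-enolate and the resulting 1,3-diketone accepts N2 from the sulfonyl azide with loss of the trifluoroacetyl group, leaving the diazo carbon between the ketone carbonyl and the terminal methyl.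

Step 21
Reactants: 35 (1E)-4-diazo-2-(C45 chain)-1-phenylpent-1-en-3-one
Product: 39 2-methyl-3-(C45 chain)naphthalen-1-ol, via E-vinylketene 36 (not isolated), via cyclobutenone 37 (not isolated), via Z-vinylketene 38 (not isolated)
Conditions: hν (365 nm), degassed toluene (0.01 M), rt, until N2 evolution ends; then 110 °C, dark, Ar
Reagents that add atoms: none
Why: Irradiation expels N2 from 35 and the alkenyl carbon shifts from the carbonyl carbon to the diazo carbon (Wolff rearrangement), which makes the C2–C3 bond of ring B and gives the styryl(methyl)ketene 36 with the alkene geometry retained. The closest known reaction type is the photochemical diazo ketone variant of the Danheiser benzannulation, joined to the known thermolysis of 4-arylcyclobutenones to 1-naphthols. Ketene 36, whose phenyl group points away from the ketene carbon, closes by 4π electrocyclisation to cyclobutenone 37; at 110 °C this ring reopens reversibly, and each time the phenyl group rotates inward ketene 38 forms, which closes ring B by 6π electrocyclisation of the ketene carbon onto an ortho carbon (C1–C8a bond) and then tautomerises irreversibly to the aromatic naphthol. No stereocentre is created; the step is stereoconvergent because both geometric isomers of 35 and both epimers of 37 drain into the one product, and the two ortho carbons of the unsubstituted phenyl ring are equivalent, so no regiochemical question arises. The selectivity needed is alkenyl shift over 1,2-hydride shift from the methyl group on the diazo carbon and over carbene capture by the nearby chain alkene, which direct unsensitised irradiation and the good migratory aptitude of an sp2 carbon should favour, while high dilution suppresses ketene dimerisation.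

Step 22
Reactants: 39 2-methyl-3-(C45 chain)naphthalen-1-ol
Product: 40 2-methyl-3-(C45 chain)naphthalene-1,4-dione (CNP0265071.1)
Conditions: Co(salen) (cat., divalent cobalt), O2 (1 atm), DMF/THF, rt, dark
Reagents that add atoms: dioxygen, O=O
Why: Co(salen)-catalysed aerobic para-oxidation of a phenol delivers oxygen to C4, the only free position conjugated to the hydroxyl (C2 is blocked), and should leave the isolated trisubstituted alkenes alone.

**Compound list**

1 | (2E,6E)-farnesol | CC(C)=CCC/C(C)=C/CC/C(C)=C/CO | starting material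
2 | (2E,6E)-3,7,11-trimethyldodeca-2,6,10-trien-1-yl acetate | CC(C)=CCC/C(C)=C/CC/C(C)=C/COC(C)=O | intermediate
3 | (2E,6E,10E)-12-hydroxy-3,7,11-trimethyldodeca-2,6,10-trien-1-yl acetate | OC/C(C)=C/CC/C(C)=C/CC/C(C)=C/COC(C)=O | intermediate
4 | (2E,6E,10E)-12-bromo-3,7,11-trimethyldodeca-2,6,10-trien-1-yl acetate | BrC/C(C)=C/CC/C(C)=C/CC/C(C)=C/COC(C)=O | intermediate
5 | (2E,6E)-1-bromo-3,7,11-trimethyldodeca-2,6,10-triene (farnesyl bromide) | CC(C)=CCC/C(C)=C/CC/C(C)=C/CBr | starting material
6 | {[(2E,6E)-3,7,11-trimethyldodeca-2,6,10-trien-1-yl]sulfonyl}benzene | CC(C)=CCC/C(C)=C/CC/C(C)=C/CS(=O)(=O)c1ccccc1 | intermediate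
7 | 1-lithio derivative of 6 | CC(C)=CCC/C(C)=C/CC/C(C)=C/C([Li])S(=O)(=O)c1ccccc1 | intermediate (not isolated)
8 | (2E,6E,10E,14E,18E)-3,7,11,15,19,23-hexamethyl-13-(phenylsulfonyl)tetracosa-2,6,10,14,18,22-hexaen-1-yl acetate, racemic at C13 | CC(C)=CCC/C(C)=C/CC/C(C)=C/C(S(=O)(=O)c1ccccc1)C/C(C)=C/CC/C(C)=C/CC/C(C)=C/COC(C)=O | intermediate
9 | (2E,6E,10E,14E,18E)-3,7,11,15,19,23-hexamethyl-13-(phenylsulfonyl)tetracosa-2,6,10,14,18,22-hexaen-1-ol | CC(C)=CCC/C(C)=C/CC/C(C)=C/C(S(=O)(=O)c1ccccc1)C/C(C)=C/CC/C(C)=C/CC/C(C)=C/CO | intermediate (not isolated)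
10 | (2E,6E,10E,14E,18E)-3,7,11,15,19,23-hexamethyltetracosa-2,6,10,14,18,22-hexaen-1-ol (all-E-hexaprenol) | CC(C)=CCC/C(C)=C/CC/C(C)=C/CC/C(C)=C/CC/C(C)=C/CC/C(C)=C/CO | intermediate
11 | hexaprenyl bromide | CC(C)=CCC/C(C)=C/CC/C(C)=C/CC/C(C)=C/CC/C(C)=C/CC/C(C)=C/CBr | intermediate (not isolated)
12 | hexaprenyl phenyl sulfone | CC(C)=CCC/C(C)=C/CC/C(C)=C/CC/C(C)=C/CC/C(C)=C/CC/C(C)=C/CS(=O)(=O)c1ccccc1 | intermediate
13 | (2R)-3-bromo-2-methylpropan-1-ol | OC[C@@H](C)CBr | starting material
14 | [(2R)-3-bromo-2-methylpropoxy](tert-butyl)dimethylsilane | CC(C)(C)[Si](C)(C)OC[C@@H](C)CBr | intermediate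
15 | (6S)-8-bromo-2,6-dimethyloct-2-ene ((S)-citronellyl bromide) | BrCC[C@@H](C)CCC=C(C)C | starting material
16 | {(2R)-3-[(tert-butyldimethylsilyl)oxy]-2-methylpropyl}magnesium bromide | CC(C)(C)[Si](C)(C)OC[C@@H](C)C[Mg]Br | intermediate (not isolated)
17 | tert-butyldimethyl{[(2S,6R)-2,6,10-trimethylundec-9-en-1-yl]oxy}silane | CC(C)(C)[Si](C)(C)OC[C@@H](C)CCC[C@@H](C)CCC=C(C)C | intermediate
18 | (4R,8S)-9-[(tert-butyldimethylsilyl)oxy]-4,8-dimethylnonanal | CC(C)(C)[Si](C)(C)OC[C@@H](C)CCC[C@@H](C)CCC=O | intermediate (not isolated)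
19 | (4R,8S)-9-[(tert-butyldimethylsilyl)oxy]-4,8-dimethylnonan-1-ol | CC(C)(C)[Si](C)(C)OC[C@@H](C)CCC[C@@H](C)CCCO | intermediate
20 | tert-butyl{[(2S,6R)-9-iodo-2,6-dimethylnonyl]oxy}dimethylsilane | CC(C)(C)[Si](C)(C)OC[C@@H](C)CCC[C@@H](C)CCCI | intermediate
21 | tert-butyl{[(2S,6R)-2,6-dimethyl-11-(trimethylsilyl)undec-10-yn-1-yl]oxy}dimethylsilane | CC(C)(C)[Si](C)(C)OC[C@@H](C)CCC[C@@H](C)CCCC#C[Si](C)(C)C | intermediate
22 | (2S,6R)-2,6-dimethyl-11-(trimethylsilyl)undec-10-yn-1-ol | OC[C@@H](C)CCC[C@@H](C)CCCC#C[Si](C)(C)C | intermediate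
23 | [(6R,10S)-11-iodo-6,10-dimethylundec-1-yn-1-yl]trimethylsilane | IC[C@@H](C)CCC[C@@H](C)CCCC#C[Si](C)(C)C | intermediate
24 | 1-lithio derivative of 12 | CC(C)=CCC/C(C)=C/CC/C(C)=C/CC/C(C)=C/CC/C(C)=C/CC/C(C)=C/C([Li])S(=O)(=O)c1ccccc1 | intermediate (not isolated)
25 | [(6R,10S,13E,17E,21E,25E,29E)-6,10,14,18,22,26,30,34-octamethyl-12-(phenylsulfonyl)pentatriaconta-13,17,21,25,29,33-hexaen-1-yn-1-yl]trimethylsilane, both epimers at C12 | CC(C)=CCC/C(C)=C/CC/C(C)=C/CC/C(C)=C/CC/C(C)=C/CC/C(C)=C/C(S(=O)(=O)c1ccccc1)C[C@@H](C)CCC[C@@H](C)CCCC#C[Si](C)(C)C | intermediate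
26 | [(6R,10S,13E,17E,21E,25E,29E)-6,10,14,18,22,26,30,34-octamethylpentatriaconta-13,17,21,25,29,33-hexaen-1-yn-1-yl]trimethylsilane | CC(C)=CCC/C(C)=C/CC/C(C)=C/CC/C(C)=C/CC/C(C)=C/CC/C(C)=C/CC[C@@H](C)CCC[C@@H](C)CCCC#C[Si](C)(C)C | intermediate (not isolated)
27 | (6R,10S,13E,17E,21E,25E,29E)-6,10,14,18,22,26,30,34-octamethylpentatriaconta-13,17,21,25,29,33-hexaen-1-yne | CC(C)=CCC/C(C)=C/CC/C(C)=C/CC/C(C)=C/CC/C(C)=C/CC/C(C)=C/CC[C@@H](C)CCC[C@@H](C)CCCC#C | intermediate
28 | benzaldehyde | O=Cc1ccccc1 | starting material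
29 | pent-1-en-3-one (ethyl vinyl ketone) | C=CC(=O)CC | starting material
30 | 2-[hydroxy(phenyl)methyl]pent-1-en-3-one, racemic | C=C(C(O)c1ccccc1)C(=O)CC | intermediate
31 | (1Z)-2-(bromomethyl)-1-phenylpent-1-en-3-one | BrC/C(=C\c1ccccc1)C(=O)CC | intermediate
32 | dimethyl[(1E,6R,10S,13E,17E,21E,25E,29E)-2,6,10,14,18,22,26,30,34-nonamethylpentatriaconta-1,13,17,21,25,29,33-heptaen-1-yl]alane | CC(C)=CCC/C(C)=C/CC/C(C)=C/CC/C(C)=C/CC/C(C)=C/CC/C(C)=C/CC[C@@H](C)CCC[C@@H](C)CCC/C(C)=C/[Al](C)C | intermediate (not isolated)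
33 | (1E)-2-(C45 chain)-1-phenylpent-1-en-3-one | CC(C)=CCC/C(C)=C/CC/C(C)=C/CC/C(C)=C/CC/C(C)=C/CC/C(C)=C/CC[C@@H](C)CCC[C@@H](C)CCC/C(C)=C/C/C(=C\c1ccccc1)C(=O)CC | intermediate
34 | (5E)-1,1,1-trifluoro-3-methyl-5-(C45 chain)-6-phenylhex-5-ene-2,4-dione, both epimers at C3 | CC(C)=CCC/C(C)=C/CC/C(C)=C/CC/C(C)=C/CC/C(C)=C/CC/C(C)=C/CC[C@@H](C)CCC[C@@H](C)CCC/C(C)=C/C/C(=C\c1ccccc1)C(=O)C(C)C(=O)C(F)(F)F | intermediate (not isolated)
35 | (1E)-4-diazo-2-(C45 chain)-1-phenylpent-1-en-3-one | CC(C)=CCC/C(C)=C/CC/C(C)=C/CC/C(C)=C/CC/C(C)=C/CC/C(C)=C/CC[C@@H](C)CCC[C@@H](C)CCC/C(C)=C/C/C(=C\c1ccccc1)C(=O)C(C)=[N+]=[N-] | intermediate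
36 | (3E)-2-methyl-3-(C45 chain)-4-phenylbuta-1,3-dien-1-one (phenyl trans to the ketene-bearing carbon) | CC(C)=CCC/C(C)=C/CC/C(C)=C/CC/C(C)=C/CC/C(C)=C/CC/C(C)=C/CC[C@@H](C)CCC[C@@H](C)CCC/C(C)=C/C/C(=C\c1ccccc1)C(C)=C=O | intermediate (not isolated)
37 | 2-methyl-3-(C45 chain)-4-phenylcyclobut-2-en-1-one, both configurations at C4 | CC(C)=CCC/C(C)=C/CC/C(C)=C/CC/C(C)=C/CC/C(C)=C/CC/C(C)=C/CC[C@@H](C)CCC[C@@H](C)CCC/C(C)=C/CC1=C(C)C(=O)C1c1ccccc1 | intermediate (not isolated)
38 | (3Z)-2-methyl-3-(C45 chain)-4-phenylbuta-1,3-dien-1-one (phenyl cis to the ketene-bearing carbon) | CC(C)=CCC/C(C)=C/CC/C(C)=C/CC/C(C)=C/CC/C(C)=C/CC/C(C)=C/CC[C@@H](C)CCC[C@@H](C)CCC/C(C)=C/C/C(=C/c1ccccc1)C(C)=C=O | intermediate (not isolated)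
39 | 2-methyl-3-(C45 chain)naphthalen-1-ol | CC(C)=CCC/C(C)=C/CC/C(C)=C/CC/C(C)=C/CC/C(C)=C/CC/C(C)=C/CC[C@@H](C)CCC[C@@H](C)CCC/C(C)=C/Cc1cc2ccccc2c(O)c1C | intermediate
40 | 2-methyl-3-[(2E,7R,11S,14E,18E,22E,26E,30E)-3,7,11,15,19,23,27,31,35-nonamethylhexatriaconta-2,14,18,22,26,30,34-heptaen-1-yl]naphthalene-1,4-dione | CC(C)=CCC/C(C)=C/CC/C(C)=C/CC/C(C)=C/CC/C(C)=C/CC/C(C)=C/CC[C@@H](C)CCC[C@@H](C)CCC/C(C)=C/CC1=C(C)C(=O)c2ccccc2C1=O | target

**Totals**

Total step count: 22.
Longest linear sequence: 13 steps (13 → 14 → 17 → 19 → 20 → 21 → 22 → 23 → 25 → 27 → 33 → 35 → 39 → 40; steps 8–16 and 19–22).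

**The three steps most likely to fail**

1. Step 21. The excited diazo ketone may be diverted into a 1,2-hydride shift from the adjacent methyl group or into carbene capture by the neighbouring chain alkene instead of the alkenyl shift. The ketene may also dimerise, or the cascade may stall at the cyclobutenone if inward rotation of the phenyl group is too slow. The fallback abandons ring construction and attaches the chain to a preformed quinone. It sets out from alkyne 27 and comes back at 40. Commercial menadione is chloromethylated (aqueous formaldehyde, HCl gas, AcOH) to 2-(chloromethyl)-3-methylnaphthalene-1,4-dione F1. Alkyne 27 is carboaluminated exactly as in step 19 to alane 32, which is cross-coupled with F1 under zerovalent nickel catalysis (NiCl2(PPh3)2 reduced with n-BuLi, THF, rt) to give 40 directly.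

2. Step 19. The alkenylalane or residual methylalane may add to the enone of 31 (1,2- or conjugate addition) faster than palladium turns over, or coupling may occur at the benzylic allyl terminus. The fallback builds the enone by enolate alkylation and olefination instead. It sets out from alkyne 27 and comes back at 33. Alane 32 is converted into its ate complex with n-BuLi and treated with paraformaldehyde, and aqueous HCl work-up gives the C45 allylic alcohol F2. PBr3 in Et2O at −10 °C gives the C45 allylic bromide F3. F3 alkylates the sodium salt of commercial diethyl (2-oxobutyl)phosphonate (NaH, THF) to give the α-alkylated β-ketophosphonate F4. Horner–Wadsworth–Emmons olefination of F4 with benzaldehyde 28 (NaH, THF, reflux) gives 33 as a mixture of geometric isomers, which step 21 tolerates.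

3. Step 20. Enolisation may be incomplete or misdirected (deprotonation at the doubly allylic CH2), the deacylative transfer at the substituted carbon may be sluggish, and the diazo group may add to the enone or the chain alkene on standing. The fallback makes the diazo ketone by acylation of a diazoalkane instead of by diazo transfer. It sets out from alkyne 27 and comes back at 35. Alane 32 is coupled (Pd(PPh3)4, THF) with commercial methyl (2Z)-2-(bromomethyl)-3-phenylprop-2-enoate to give methyl (2E)-2-(C45 chain)-3-phenylprop-2-enoate F5. LiOH in THF/MeOH/H2O gives the acid F6. Ethyl chloroformate and Et3N in THF at −15 °C give the mixed anhydride F7, which is not isolated and is treated with excess ethereal diazoethane at 0 °C to give 35.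

**Further compounds**

F1 | step 21 | 2-(chloromethyl)-3-methylnaphthalene-1,4-dione | CC1=C(CCl)C(=O)c2ccccc2C1=O
F2 | step 19 | (2E,7R,11S,14E,18E,22E,26E,30E)-3,7,11,15,19,23,27,31,35-nonamethylhexatriaconta-2,14,18,22,26,30,34-heptaen-1-ol | CC(C)=CCC/C(C)=C/CC/C(C)=C/CC/C(C)=C/CC/C(C)=C/CC/C(C)=C/CC[C@@H](C)CCC[C@@H](C)CCC/C(C)=C/CO
F3 | step 19 | (2E,7R,11S,14E,18E,22E,26E,30E)-1-bromo-3,7,11,15,19,23,27,31,35-nonamethylhexatriaconta-2,14,18,22,26,30,34-heptaene | CC(C)=CCC/C(C)=C/CC/C(C)=C/CC/C(C)=C/CC/C(C)=C/CC/C(C)=C/CC[C@@H](C)CCC[C@@H](C)CCC/C(C)=C/CBr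
F4 | step 19 | diethyl [1-(C45 chain)-2-oxobutyl]phosphonate, both epimers at C1 | CC(C)=CCC/C(C)=C/CC/C(C)=C/CC/C(C)=C/CC/C(C)=C/CC/C(C)=C/CC[C@@H](C)CCC[C@@H](C)CCC/C(C)=C/CC(C(=O)CC)P(=O)(OCC)OCC
F5 | step 20 | methyl (2E)-2-(C45 chain)-3-phenylprop-2-enoate | CC(C)=CCC/C(C)=C/CC/C(C)=C/CC/C(C)=C/CC/C(C)=C/CC/C(C)=C/CC[C@@H](C)CCC[C@@H](C)CCC/C(C)=C/C/C(=C\c1ccccc1)C(=O)OC
F6 | step 20 | (2E)-2-(C45 chain)-3-phenylprop-2-enoic acid | CC(C)=CCC/C(C)=C/CC/C(C)=C/CC/C(C)=C/CC/C(C)=C/CC/C(C)=C/CC[C@@H](C)CCC[C@@H](C)CCC/C(C)=C/C/C(=C\c1ccccc1)C(=O)O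
F7 | step 20 | ethyl carbonic anhydride of F6 | CC(C)=CCC/C(C)=C/CC/C(C)=C/CC/C(C)=C/CC/C(C)=C/CC/C(C)=C/CC[C@@H](C)CCC[C@@H](C)CCC/C(C)=C/C/C(=C\c1ccccc1)C(=O)OC(=O)OCC
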